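The target, read from its SMILES, is the ent-labdane (4S,5S,6R,9R,10S). Everything rests on cutting C1–C10. Quaternary C10 is the junction of rings A and B and carries the C20 methyl, so a ring B methylenecyclohexane with an exocyclic C10=C20 alkene is a latent tertiary C10 radical together with its methyl. The precursor carries on C5 the quaternary C4 (C19 methyl, C18 ester) acylated as a C3 vinyl ketone; C4, C5 and C6 are already set. In one operation, iron-hydride hydrogen-atom transfer to C20 and 6-endo Giese addition of C10 to C1 close ring A, create the C20 methyl and fix the trans ring fusion.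

Key step: step 7

Remark (numbering): labdane numbering is used for all intermediates; the C4 carboxyl carbon is called C18 and the C4 methyl C19. In the target C20 and C19 are axial on one face, H5 and H9 axial on the other, and the C18 carboxyl, the C6 acetate and the C9 side chain are equatorial.

Remark (structure check): the (R)-silyloxy enone maps onto 6R. The key-step precursor is (4R,5S,6R) and its product (4R,5S,6R,10R); these are the target's 4S,5S,6R,10S arrangement, and only the CIP ranks change when C3 and C9 lose their oxygen.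

Remark (C4): the Ireland–Claisen that joins C4 to C5 places the lithium-chelating group cis to the enolate oxygen. Through a chair, this group becomes the equatorial C18 carboxyl only if the tethering carboxyl becomes the C3 carbonyl. The partner is therefore a methylmalonate half-ester. A β-hydroxy-ester partner whose own carboxyl became C18 would give the C4 epimer by the same model.

Remark (ester): C18 is carried as a 2-(trimethylsilyl)ethyl ester, because a methyl ester on quaternary C4 could not be cleaved at the end without loss of the C6 acetate.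

Step 1
Reactants: 1 (4R)-4-[(tert-butyldimethylsilyl)oxy]cyclohex-2-en-1-one; 2 formaldehyde
Product: 3 (4R)-4-[(tert-butyldimethylsilyl)oxy]-2-(hydroxymethyl)cyclohex-2-en-1-one
Conditions: 37% aq. CH2O, DMAP (20 mol %), THF, 23 °C
Reagents that add atoms: none
Why: Morita–Baylis–Hillman hydroxymethylation at the enone α-carbon (future C10) brings in C20 as an allylic alcohol; the silyloxy stereocenter (future C6) is not touched.

Step 2
Reactants: 3
Product: 5 [(8R)-8-[(tert-butyldimethylsilyl)oxy]-1,4-dioxaspiro[4.5]dec-6-en-6-yl]methanol, via trimethylsilyl ether 4 (not isolated)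
Conditions: Me3SiOCH2CH2OSiMe3, Me3SiOTf (5 mol %), CH2Cl2, −78 → −20 °C; pyridine quench; then K2CO3 (cat.), MeOH, 0 °C
Reagents that add atoms: 1,2-bis(trimethylsilyloxy)ethane, C[Si](C)(C)OCCO[Si](C)(C)C
Why: Noyori ketalisation at low temperature masks the future C9 ketone without moving the double bond or cleaving the secondary silyl ether, and methanolysis frees the primary alcohol that is silylated on the way.

Step 3
Reactants: 6 2,2,5-trimethyl-1,3-dioxane-4,6-dione; 7 2-(trimethylsilyl)ethanol
Product: 8 2-methyl-3-oxo-3-[2-(trimethylsilyl)ethoxy]propanoic acid (racemic)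
Conditions: toluene, 80 °C
Reagents that add atoms: none
Why: Ring-opening alcoholysis of the Meldrum's acid derivative with loss of acetone gives the malonic half-ester; its stereocenter is erased later by enolisation.

Step 4
Reactants: 5; 8
Product: 9 mixed methylmalonate of 5 and 2-(trimethylsilyl)ethanol (both malonate epimers)
Conditions: DCC, DMAP (10 mol %), CH2Cl2, 0 → 23 °C
Reagents that add atoms: none
Why: Steglich esterification of the primary allylic alcohol; no ring stereocenter is affected.

Step 5
Reactants: 9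
Product: 12 malonic half-acid (4R,5S,6R) with exocyclic C10=C20 and free C3 carboxyl, via silyl ketene acetal 10 (not isolated), via trimethylsilyl ester 11 (not isolated)
Conditions: LiN(SiMe3)2, Me3SiCl, THF, −78 → 23 °C; then toluene, 80 °C; aq. NaH2PO4 work-up
Reagents that add atoms: none
Why: Ireland–Claisen rearrangement of a malonate: the lithium enolate is chelated by both carbonyl oxygens, so silylation should give the (Z)-ketene acetal 10 with the C18 ester cis to OSiMe3, and the chair [3,3] shift forms C4–C5 anti to the C6 silyl ether (5S), puts the C19 methyl axial and the ester equatorial (4R), and moves the alkene to exocyclic C10=C20.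

Step 6
Reactants: 12; 13 tributyl(vinyl)stannane
Product: 15 2-(trimethylsilyl)ethyl (2R)-2-[(7S,8R)-8-[(tert-butyldimethylsilyl)oxy]-6-methylidene-1,4-dioxaspiro[4.5]decan-7-yl]-2-methyl-3-oxopent-4-enoate, via acid chloride 14 (not isolated)
Conditions: 1-chloro-N,N,2-trimethylprop-1-en-1-amine, CH2Cl2, 0 → 23 °C; then 13, Pd(PPh3)4 (5 mol %), toluene, 60 °C
Reagents that add atoms: none
Why: Neutral conversion of the acid into acid chloride 14, then Stille acylation (oxidative addition of zerovalent palladium to the acyl chloride, vinyl transfer from tin) should give the vinyl ketone without acid or base that could touch the ketal; no stereocenter changes.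

Step 7
Reactants: 15
Product: 18 3-oxo trans-decalin (4R,5S,6R,10R) with C9 ketal and C6 silyl ether, via tertiary C10 radical 16 (not isolated), via α-keto radical 17 (not isolated)
Conditions: Fe(acac)3 (30 mol %), PhSiH3 (2.5 equiv), EtOH/(CH2OH)2 (5:1), 0.01 M, degassed, 60 °C
Reagents that add atoms: none
Why: An iron hydride formed from Fe(acac)3 and PhSiH3 should transfer a hydrogen atom to C20 of the electron-rich 1,1-disubstituted alkene (Markovnikov) to give the nucleophilic tertiary C10 radical 16, which adds to the terminal carbon C1 of the vinyl ketone; the α-keto radical 17 is then reduced by divalent iron and protonated by ethanol. The closest known reaction type is the intramolecular metal-hydride hydrogen-atom-transfer Giese reaction (reductive olefin coupling), which is established for the formation of quaternary carbons. Ring A closes in the 6-endo-trig mode, which is polarity-matched and should outrun 5-exo attack at the α-carbon C2. C10 is the only new stereocenter and is controlled by C5: the C4 substituent and the C6 silyl ether stay trans-diequatorial on ring B (an axial C4 group would clash with the axial dioxolane oxygen on C9), so the acryloyl arm reaches C10 along the ring periphery next to H5, and a chair-like transition state with the C19 methyl axial makes the new C1–C10 bond equatorial and C20 axial, anti to H5. The step needs hydrogen-atom transfer to the exocyclic alkene in preference to the enone, and trans ring fusion; the first should follow from the faster transfer to the electron-rich alkene at high dilution, the second from the diequatorial lock of ring B.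

Step 8
Reactants: 18
Product: 19 (3R)-3-hydroxy ester (3R,4R,5S,6R,10R)
Conditions: NaBH4, MeOH/THF, 0 °C
Reagents that add atoms: none
Why: Borohydride reduction of the C3 ketone; hydride should enter on the axial trajectory away from the axial C19 methyl to give the equatorial alcohol, whose configuration is erased in step 10.

Step 9
Reactants: 19
Product: 20 O-(imidazol-1-ylthiocarbonyl) derivative of 19
Conditions: 1,1'-thiocarbonyldiimidazole, DMAP, ClCH2CH2Cl, 80 °C
Reagents that add atoms: 1,1'-thiocarbonyldiimidazole, S=C(n1ccnc1)n1ccnc1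
Why: Thioacylation of the hindered alcohol under neutral conditions (no alkoxide, hence no retro-aldol opening of the β-hydroxy ester) gives the thionocarbamate needed for Barton–McCombie deoxygenation.

Step 10
Reactants: 20
Product: 21 3-deoxy decalin ester (4S,5S,6R,10R) with C9 ketal
Conditions: Bu3SnH, AIBN (cat.), toluene, 110 °C
Reagents that add atoms: none
Why: Barton–McCombie radical deoxygenation: the tin radical adds to sulfur, the C3–O bond fragments and the C3 radical takes hydrogen from Bu3SnH; no stereocenter is affected.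

Step 11
Reactants: 21
Product: 22 C9 ketone (4S,5S,6R,10R)
Conditions: PPTS, acetone/H2O (10:1), 55 °C
Reagents that add atoms: water, O
Why: Mild acid-catalysed acetal hydrolysis frees the C9 ketone while the hindered secondary silyl ether and the silylethyl ester stay.

Step 12
Reactants: 22; 2 formaldehyde (as paraformaldehyde)
Product: 24 8-methylidene C9 ketone (4S,5S,6R,10R), via Mannich base 23 (not isolated)
Conditions: (CH2O)n, i-Pr2NH·CF3CO2H, CF3CO2H (10 mol %), THF, 65 °C; used at once
Reagents that add atoms: none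
Why: Mannich reaction at C8, the only enolisable α-position, followed by β-elimination of the amine in the same flask (α-methylenation) installs C17.

Step 13
Reactants: 24; 25 allylmagnesium bromide
Product: 27 methyl carbonate of the (9R)-9-allyl-8-methylidene-9-ol, via magnesium alkoxide 26 (not isolated)
Conditions: THF, −78 °C; then ClCO2Me, −78 → 23 °C
Reagents that add atoms: methyl chloroformate, COC(=O)Cl
Why: Grignard 1,2-addition of the allyl reagent to the hindered enone, expected from the face away from the axial C20 methyl, and acylation of alkoxide 26 below room temperature give the tertiary allylic carbonate; this C9 configuration is lost in step 14, so either epimer serves.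

Step 14
Reactants: 27
Product: 28 2-(trimethylsilyl)ethyl (4S,5S,6R,9R,10S)-6-[(tert-butyldimethylsilyl)oxy]-14,15,16-trinorlabda-8(17),12-dien-18-oate
Conditions: Pd(OAc)2 (5 mol %), n-Bu3P (5 mol %), HCO2H, Et3N, THF, 40 °C
Reagents that add atoms: none
Why: Palladium-catalysed formate hydrogenolysis of an allylic carbonate: ionisation gives an allylpalladium that can change face through its primary C17 terminus, and hydride from formate should go to the more substituted terminus C9 on the face away from the axial C20 methyl, which gives the C8=C17 methylene and 9R (H9 axial, side chain equatorial).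

Step 15
Reactants: 28; 29 methacrolein
Product: 30 (12E)-14-oxo-15-norlabda-8(17),12-dien-18-oate (silyl ether and silylethyl ester as in 28)
Conditions: second-generation Hoveyda–Grubbs catalyst RuCl2(H2IMes)(=CH–C6H4-2-Oi-Pr) (5 mol %), CH2Cl2, 40 °C
Reagents that add atoms: none
Why: Olefin cross-metathesis of the monosubstituted alkene with methacrolein, thermodynamically E-selective for the trisubstituted enal; the hindered 1,1-disubstituted C8=C17 alkene should not take part.

Step 16
Reactants: 30
Product: 31 2-(trimethylsilyl)ethyl (4S,5S,6R,9R,10S,12E)-6-[(tert-butyldimethylsilyl)oxy]labda-8(17),12,14-trien-18-oate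
Conditions: Ph3PCH3Br, KOt-Bu, THF, 0 °C
Reagents that add atoms: methyltriphenylphosphonium bromide, C[P+](c1ccccc1)(c1ccccc1)c1ccccc1.[Br-]
Why: Wittig methylenation of the enal completes the (12E)-12,14-diene; the hindered C18 ester is inert to the ylide.

Step 17
Reactants: 31
Product: 32 2-(trimethylsilyl)ethyl (4S,5S,6R,9R,10S,12E)-6-hydroxylabda-8(17),12,14-trien-18-oate
Conditions: HF·pyridine, pyridine, THF, 0 → 23 °C
Reagents that add atoms: none
Why: Buffered acidic fluoride desilylation cleaves the secondary silyl ether, while the 2-(trimethylsilyl)ethyl ester, which needs free fluoride ion, should stay.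

Step 18
Reactants: 32
Product: 33 2-(trimethylsilyl)ethyl (4S,5S,6R,9R,10S,12E)-6-acetoxylabda-8(17),12,14-trien-18-oate
Conditions: Ac2O, DMAP, pyridine, CH2Cl2, 23 °C
Reagents that add atoms: acetic anhydride, CC(=O)OC(C)=O
Why: DMAP-catalysed acetylation of the equatorial C6 alcohol; no carboxylic acid is present that could lactonise or form a mixed anhydride.

Step 19
Reactants: 33
Product: 34 (4S,5S,6R,9R,10S,12E)-6-acetoxylabda-8(17),12,14-trien-18-oic acid (target)
Conditions: Bu4NF, THF, 0 → 23 °C; 1 M HCl to pH 4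
Reagents that add atoms: none
Why: Fluoride-induced fragmentation of the 2-(trimethylsilyl)ethyl ester (attack at silicon, loss of ethene) releases the hindered C18 carboxylate without nucleophilic attack at any carbonyl, so the C6 acetate should survive.

Compound list
1 | (4R)-4-[(tert-butyldimethylsilyl)oxy]cyclohex-2-en-1-one | O=C1C=C[C@H](O[Si](C)(C)C(C)(C)C)CC1 | starting material
2 | formaldehyde | C=O | starting material
3 | (4R)-4-[(tert-butyldimethylsilyl)oxy]-2-(hydroxymethyl)cyclohex-2-en-1-one | O=C1C(CO)=C[C@H](O[Si](C)(C)C(C)(C)C)CC1 | intermediate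
4 | trimethylsilyl ether of 5 (not isolated) | O1CCOC12CC[C@@H](O[Si](C)(C)C(C)(C)C)C=C2CO[Si](C)(C)C | intermediate
5 | [(8R)-8-[(tert-butyldimethylsilyl)oxy]-1,4-dioxaspiro[4.5]dec-6-en-6-yl]methanol | O1CCOC12CC[C@@H](O[Si](C)(C)C(C)(C)C)C=C2CO | intermediate
6 | 2,2,5-trimethyl-1,3-dioxane-4,6-dione | CC1C(=O)OC(C)(C)OC1=O | starting material
7 | 2-(trimethylsilyl)ethanol | C[Si](C)(C)CCO | starting material
8 | 2-methyl-3-oxo-3-[2-(trimethylsilyl)ethoxy]propanoic acid (racemic) | CC(C(=O)O)C(=O)OCC[Si](C)(C)C | intermediate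
9 | 1-{[(8R)-8-[(tert-butyldimethylsilyl)oxy]-1,4-dioxaspiro[4.5]dec-6-en-6-yl]methyl} 3-[2-(trimethylsilyl)ethyl] 2-methylpropanedioate (both epimers at the malonate carbon) | O1CCOC12CC[C@@H](O[Si](C)(C)C(C)(C)C)C=C2COC(=O)C(C)C(=O)OCC[Si](C)(C)C | intermediate
10 | (Z)-trimethylsilyl ketene acetal of 9 (Me3SiO cis to the silylethyl ester, methyl cis to the allylic oxygen; not isolated) | O1CCOC12CC[C@@H](O[Si](C)(C)C(C)(C)C)C=C2CO/C(O[Si](C)(C)C)=C(\C)C(=O)OCC[Si](C)(C)C | intermediate
11 | trimethylsilyl ester of 12 (not isolated) | O1CCOC12CC[C@@H](O[Si](C)(C)C(C)(C)C)[C@@H](C2=C)[C@@](C)(C(=O)OCC[Si](C)(C)C)C(=O)O[Si](C)(C)C | intermediate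
12 | (2R)-2-[(7S,8R)-8-[(tert-butyldimethylsilyl)oxy]-6-methylidene-1,4-dioxaspiro[4.5]decan-7-yl]-2-methyl-3-oxo-3-[2-(trimethylsilyl)ethoxy]propanoic acid (labdane numbering 4R,5S,6R; free carboxyl = C3) | O1CCOC12CC[C@@H](O[Si](C)(C)C(C)(C)C)[C@@H](C2=C)[C@@](C)(C(=O)OCC[Si](C)(C)C)C(=O)O | intermediate
13 | tributyl(vinyl)stannane | C=C[Sn](CCCC)(CCCC)CCCC | starting material
14 | acid chloride of 12 (C3 as COCl; not isolated) | O1CCOC12CC[C@@H](O[Si](C)(C)C(C)(C)C)[C@@H](C2=C)[C@@](C)(C(=O)OCC[Si](C)(C)C)C(=O)Cl | intermediate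
15 | 2-(trimethylsilyl)ethyl (2R)-2-[(7S,8R)-8-[(tert-butyldimethylsilyl)oxy]-6-methylidene-1,4-dioxaspiro[4.5]decan-7-yl]-2-methyl-3-oxopent-4-enoate (key-step precursor; labdane numbering 4R,5S,6R) | O1CCOC12CC[C@@H](O[Si](C)(C)C(C)(C)C)[C@@H](C2=C)[C@@](C)(C(=O)OCC[Si](C)(C)C)C(=O)C=C | intermediate
16 | tertiary C10 radical formed from 15 by hydrogen-atom transfer to C20 (not isolated) | O1CCOC12CC[C@@H](O[Si](C)(C)C(C)(C)C)[C@@H]([C]2C)[C@@](C)(C(=O)OCC[Si](C)(C)C)C(=O)C=C | intermediate
17 | cyclised C2 (α-keto) radical (not isolated) | O1CCOC12CC[C@@H](O[Si](C)(C)C(C)(C)C)[C@H]3[C@@]2(C)C[CH]C(=O)[C@]3(C)C(=O)OCC[Si](C)(C)C | intermediate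
18 | trans-decalin keto ester (4R,5S,6R,10R): C3 ketone; C4 with axial methyl (C19) and equatorial CO2CH2CH2SiMe3 (C18); C6 equatorial OSi(t-Bu)Me2; C9 ethylene ketal; C10 axial methyl (C20) anti to H5 | O1CCOC12CC[C@@H](O[Si](C)(C)C(C)(C)C)[C@H]3[C@@]2(C)CCC(=O)[C@]3(C)C(=O)OCC[Si](C)(C)C | intermediate
19 | (3R)-3-hydroxy derivative of 18 (equatorial OH; 3R,4R,5S,6R,10R) | O1CCOC12CC[C@@H](O[Si](C)(C)C(C)(C)C)[C@H]3[C@@]2(C)CC[C@@H](O)[C@]3(C)C(=O)OCC[Si](C)(C)C | intermediate
20 | O-(1H-imidazol-1-ylthiocarbonyl) derivative of 19 | O1CCOC12CC[C@@H](O[Si](C)(C)C(C)(C)C)[C@H]3[C@@]2(C)CC[C@@H](OC(=S)n4ccnc4)[C@]3(C)C(=O)OCC[Si](C)(C)C | intermediate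
21 | 3-deoxy decalin ester (4S,5S,6R,10R): as 18 with C3 = CH2 | O1CCOC12CC[C@@H](O[Si](C)(C)C(C)(C)C)[C@H]3[C@@]2(C)CCC[C@]3(C)C(=O)OCC[Si](C)(C)C | intermediate
22 | C9 ketone (4S,5S,6R,10R): as 21 with the ketal removed | O=C1CC[C@@H](O[Si](C)(C)C(C)(C)C)[C@H]2[C@@]1(C)CCC[C@]2(C)C(=O)OCC[Si](C)(C)C | intermediate
23 | 8-[(diisopropylamino)methyl] derivative of 22 (C8 unassigned; not isolated) | O=C1C(CN(C(C)C)C(C)C)C[C@@H](O[Si](C)(C)C(C)(C)C)[C@H]2[C@@]1(C)CCC[C@]2(C)C(=O)OCC[Si](C)(C)C | intermediate
24 | 8-methylidene C9 ketone (4S,5S,6R,10R) | O=C1C(=C)C[C@@H](O[Si](C)(C)C(C)(C)C)[C@H]2[C@@]1(C)CCC[C@]2(C)C(=O)OCC[Si](C)(C)C | intermediate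
25 | allylmagnesium bromide | C=CC[Mg]Br | starting material
26 | bromomagnesium alkoxide of the (9R)-9-allyl-8-methylidene-9-ol (O equatorial, allyl axial; not isolated) | Br[Mg]O[C@]1(CC=C)C(=C)C[C@@H](O[Si](C)(C)C(C)(C)C)[C@H]2[C@@]1(C)CCC[C@]2(C)C(=O)OCC[Si](C)(C)C | intermediate
27 | methyl carbonate of the (9R)-9-allyl-8-methylidene-9-ol (4S,5S,6R,9R,10R; expected epimer) | COC(=O)O[C@]1(CC=C)C(=C)C[C@@H](O[Si](C)(C)C(C)(C)C)[C@H]2[C@@]1(C)CCC[C@]2(C)C(=O)OCC[Si](C)(C)C | intermediate
28 | 2-(trimethylsilyl)ethyl (4S,5S,6R,9R,10S)-6-[(tert-butyldimethylsilyl)oxy]-14,15,16-trinorlabda-8(17),12-dien-18-oate (C9 allyl equatorial, H9 axial) | C=CC[C@@H]1C(=C)C[C@@H](O[Si](C)(C)C(C)(C)C)[C@H]2[C@@]1(C)CCC[C@]2(C)C(=O)OCC[Si](C)(C)C | intermediate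
29 | methacrolein | C=C(C)C=O | starting material
30 | 2-(trimethylsilyl)ethyl (4S,5S,6R,9R,10S,12E)-6-[(tert-butyldimethylsilyl)oxy]-14-oxo-15-norlabda-8(17),12-dien-18-oate | O=C/C(C)=C/C[C@@H]1C(=C)C[C@@H](O[Si](C)(C)C(C)(C)C)[C@H]2[C@@]1(C)CCC[C@]2(C)C(=O)OCC[Si](C)(C)C | intermediate
31 | 2-(trimethylsilyl)ethyl (4S,5S,6R,9R,10S,12E)-6-[(tert-butyldimethylsilyl)oxy]labda-8(17),12,14-trien-18-oate | C=C/C(C)=C/C[C@@H]1C(=C)C[C@@H](O[Si](C)(C)C(C)(C)C)[C@H]2[C@@]1(C)CCC[C@]2(C)C(=O)OCC[Si](C)(C)C | intermediate
32 | 2-(trimethylsilyl)ethyl (4S,5S,6R,9R,10S,12E)-6-hydroxylabda-8(17),12,14-trien-18-oate | C=C/C(C)=C/C[C@@H]1C(=C)C[C@@H](O)[C@H]2[C@@]1(C)CCC[C@]2(C)C(=O)OCC[Si](C)(C)C | intermediate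
33 | 2-(trimethylsilyl)ethyl (4S,5S,6R,9R,10S,12E)-6-acetoxylabda-8(17),12,14-trien-18-oate | C=C/C(C)=C/C[C@@H]1C(=C)C[C@@H](OC(C)=O)[C@H]2[C@@]1(C)CCC[C@]2(C)C(=O)OCC[Si](C)(C)C | intermediate
34 | (4S,5S,6R,9R,10S,12E)-6-acetoxylabda-8(17),12,14-trien-18-oic acid (ent-labdane) | C=C/C(C)=C/C[C@@H]1C(=C)C[C@@H](OC(C)=O)[C@H]2[C@@]1(C)CCC[C@]2(C)C(=O)O | target

Total step count: 19. Longest linear sequence: 18 steps (steps 1, 2 and 4–19 from compound 1; step 3 is a one-step side branch).

Steps most likely to fail

Step 7. Hydrogen-atom transfer may go to the vinyl ketone first, the C10 radical may be reduced before it closes the crowded ring, or closure may take place on the other face of C10 (cis ring fusion). The fallback sets out from 12 and comes back at 22: C10 is made by enolate alkylation and ring A is closed at C2–C3 by metathesis. Acid chloride 14, made from 12 as in step 6, would be reduced with LiAlH(Ot-Bu)3 at −78 °C to the C3 aldehyde F1, and Wittig methylenation would give the C4 vinyl compound F2. PPTS in wet acetone would free the 10-methylidene C9 ketone F3. Conjugate reduction with LiBH(s-Bu)3 and alkylation of the resulting C10 enolate with allyl bromide, anti to the bulky C5 substituent, would give the C10 allyl ketone F4. Ring-closing metathesis with the second-generation Grubbs catalyst would give the 2-ene F5, and hydrogenation over palladium on carbon would give 22.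

Step 5. The rearrangement may pass through a boat instead of the chair, which would deliver the C4 epimer, or the stabilised ketene acetal may be lost before it rearranges.

Step 14. Hydride may be delivered to C17 instead of C9, or the allylpalladium may lose a β-hydrogen to give a diene. The fallback sets out from 24 and comes back at 28: the hydrogen is brought to C9 by a sigmatropic loss of nitrogen, whose regiochemistry is fixed. Aqueous NH4Cl quench of alkoxide 26 (from 24 and 25) would give the tertiary allylic alcohol F6. Babler–Dauben oxidation with pyridinium chlorochromate would transpose it to the C17 enal F7, and NaBH4 with CeCl3 would give the primary allylic alcohol F8. Mitsunobu reaction with 2-nitrobenzenesulfonylhydrazide, PPh3 and diethyl azodicarboxylate at −30 °C would give the sulfonylhydrazine F9. On warming this would lose the sulfinic acid to give the allylic diazene F10, which would lose nitrogen with transfer of hydrogen to C9 on the face away from C20 to give 28.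

Further compounds
F1 | step 7 | C3 aldehyde: 2-(trimethylsilyl)ethyl (4R,5S,6R)-2-formyl-2-methyl acetate bearing the ring B unit of 12 | O1CCOC12CC[C@@H](O[Si](C)(C)C(C)(C)C)[C@@H](C2=C)[C@@](C)(C(=O)OCC[Si](C)(C)C)C=O
F2 | step 7 | C4 vinyl compound (C3=CH2 in place of the formyl oxygen of F1) | O1CCOC12CC[C@@H](O[Si](C)(C)C(C)(C)C)[C@@H](C2=C)[C@@](C)(C(=O)OCC[Si](C)(C)C)C=C
F3 | step 7 | 10-methylidene C9 ketone from F2 | O=C1CC[C@@H](O[Si](C)(C)C(C)(C)C)[C@@H](C1=C)[C@@](C)(C(=O)OCC[Si](C)(C)C)C=C
F4 | step 7 | C10 allyl, C10 methyl C9 ketone (allyl trans to the C5 substituent) | O=C1CC[C@@H](O[Si](C)(C)C(C)(C)C)[C@H]([C@@](C)(C(=O)OCC[Si](C)(C)C)C=C)[C@@]1(C)CC=C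
F5 | step 7 | 2,3-didehydro derivative of 22 (ring A closed, C2=C3) | O=C1CC[C@@H](O[Si](C)(C)C(C)(C)C)[C@H]2[C@@]1(C)CC=C[C@]2(C)C(=O)OCC[Si](C)(C)C
F6 | step 14 | (9R)-9-allyl-8-methylidene-9-ol (free alcohol of 27) | O[C@]1(CC=C)C(=C)C[C@@H](O[Si](C)(C)C(C)(C)C)[C@H]2[C@@]1(C)CCC[C@]2(C)C(=O)OCC[Si](C)(C)C
F7 | step 14 | 9-allyl-8(9)-en-17-al | C=CCC1=C(C=O)C[C@@H](O[Si](C)(C)C(C)(C)C)[C@H]2[C@@]1(C)CCC[C@]2(C)C(=O)OCC[Si](C)(C)C
F8 | step 14 | 9-allyl-8(9)-en-17-ol | C=CCC1=C(CO)C[C@@H](O[Si](C)(C)C(C)(C)C)[C@H]2[C@@]1(C)CCC[C@]2(C)C(=O)OCC[Si](C)(C)C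
F9 | step 14 | N-(C17-allylic) N-(2-nitrobenzenesulfonyl)hydrazine from F8 | C=CCC1=C(CN(N)S(=O)(=O)c3ccccc3[N+](=O)[O-])C[C@@H](O[Si](C)(C)C(C)(C)C)[C@H]2[C@@]1(C)CCC[C@]2(C)C(=O)OCC[Si](C)(C)C
F10 | step 14 | C17 allylic diazene | C=CCC1=C(CN=N)C[C@@H](O[Si](C)(C)C(C)(C)C)[C@H]2[C@@]1(C)CCC[C@]2(C)C(=O)OCC[Si](C)(C)C
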